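**Plan**

- Target: 2-methoxy-6-nonadecyl-1,4-benzoquinone. Ring numbering used here: C1 (C=O between C2 and C6), C2 (OMe), C3 (H), C4 (C=O), C5 (H), C6 (n-C19H39).
- Enabling feature: read around the ring, C3=C2(OMe)–C1(O)=C6(R)–C5(H)=C4=O is a vinylketene carrying a 1-methoxyvinyl group. A 4-(1-methoxyvinyl)-4-oxycyclobut-2-enone gives exactly this dienylketene on ring opening, and the para O1/O4 pair is the hydroquinone that such a cyclobutenone delivers.
- Cuts: (a) ring bond C4–C3 (6π electrocyclisation of the dienylketene; in reverse, C4 is reconnected to C1 as a cyclobutenone); (b) C1–C2 (1-methoxyvinyllithium plus a squarate carbonyl); (c) the C6–chain bond (nonadecyl Grignard, with a 1,3-carbonyl transposition that also leaves H on C5).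
- Forward order: squaric diester → semisquarate (C5–H) → C2/C3 unit onto C1 → C19 chain onto C6 with transposition (temporary four-membered ring complete) → thermal four-to-six ring expansion closing C4–C3 → oxidation to the quinone.
- Stereochemistry: the target has no stereocentre and no stereogenic double bond. The quaternary carbinol carbon of the cyclobutenones is racemic and becomes sp2. Only the torquoselectivity of ring opening (silyloxy outward) matters, and it gives the ketene geometry needed for closure.

Key step: step 4

Remark: the side chain is read as unbranched nonadecyl (19 carbons, C26H44O3 for the target); diisopropyl squarate, methyl vinyl ether and 1-bromononadecane are taken as purchasable.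

**Route**

Step 1
Reactants: 1 diisopropyl squarate
Product: 3 3-(propan-2-yloxy)cyclobut-3-ene-1,2-dione, via hydroxycyclobutenone 2 (not isolated)
Conditions: LiAlH(OtBu)3 (1.05 equiv), THF, −78 → −20 °C; then 6 M HCl, CH2Cl2, 0 °C → rt
Reagents that add atoms: water, O
Why: Monoreduction of one of the two equivalent ketone carbonyls by the mild, bulky hydride, followed by acid-induced ionisation of the carbinol and capture of the isopropoxy-stabilised cyclobutenyl cation by water (1,2-reduction then 1,3-carbonyl transposition with loss of propan-2-ol), is the standard way from a squaric diester to a semisquarate and installs the future C5–H.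

Step 2
Reactants: 4 methyl vinyl ether; 3 3-(propan-2-yloxy)cyclobut-3-ene-1,2-dione
Product: 7 4-(1-methoxyethenyl)-3-(propan-2-yloxy)-4-[(triethylsilyl)oxy]cyclobut-2-en-1-one, via 1-methoxyvinyllithium 5 (not isolated), via lithium alkoxide 6 (not isolated)
Conditions: 4, t-BuLi, THF, −78 → 0 °C; then added to 3, THF, −78 °C; then Et3SiCl, −78 → 0 °C
Reagents that add atoms: chlorotriethylsilane, CC[Si](Cl)(CC)CC
Why: α-Deprotonation of the enol ether gives an acyl-anion equivalent that should add 1,2 to the ketone-like carbonyl attached to the isopropoxy-bearing ring carbon, because the other carbonyl is deactivated as a vinylogous ester (the usual site rule for organolithium additions to alkoxycyclobutenediones), and silylation of the alkoxide in the same flask protects the tertiary carbinol, whose quaternary carbon forms racemic and later becomes sp2.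

Step 3
Reactants: 8 1-bromononadecane; 7 4-(1-methoxyethenyl)-3-(propan-2-yloxy)-4-[(triethylsilyl)oxy]cyclobut-2-en-1-one
Product: 12 4-(1-methoxyethenyl)-3-nonadecyl-4-[(triethylsilyl)oxy]cyclobut-2-en-1-one, via nonadecylmagnesium bromide 9 (not isolated), via magnesium alkoxide 10 (not isolated), via trifluoroacetate 11 (not isolated)
Conditions: 8, Mg, THF, reflux; then 7, THF, −78 → −40 °C; (CF3CO)2O, −78 °C; sat. aq. NaHCO3, 0 °C
Reagents that add atoms: water, O
Why: Stork–Danheiser 1,3-carbonyl transposition: the Grignard reagent adds 1,2 to the only carbonyl of the vinylogous ester, the alkoxide is trifluoroacetylated and ionises with help of the isopropoxy group, and water then attacks the isopropoxy-bearing carbon with loss of propan-2-ol, so that the chain sits on the ring carbon next to the silyloxy carbon and hydrogen next to the new carbonyl, while the acid-labile enol ether and silyl ether never meet a Brønsted acid (direct conjugate addition–elimination would converge on the same product).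

Step 4
Reactants: 12 4-(1-methoxyethenyl)-3-nonadecyl-4-[(triethylsilyl)oxy]cyclobut-2-en-1-one
Product: 15 3-methoxy-5-nonadecyl-4-[(triethylsilyl)oxy]phenol, via dienylketene 13 (not isolated), via cyclohexadienone 14 (not isolated)
Conditions: toluene (0.02 M), 110 °C, Ar, 2 h
Reagents that add atoms: none
Why: Heating opens the strained four-membered ring of 12 by conrotatory 4π electrocyclic cleavage of the C(=O)–C(OSiEt3) bond, the silyloxy donor rotating outward so that the 1-methoxyethenyl group turns inward and the dienylketene 13 with ketenyl and methoxyethenyl groups cis results. The ketene carbon (future C4) and the CH2 terminus of the enol ether (future C3) then join by thermal disrotatory 6π electrocyclisation, the only ring closure of the step, giving the six-membered cyclohexa-2,4-dienone 14, which enolises to the aromatic phenol 15; the step is an isomerisation with all atoms retained. The closest known reaction type is the Moore rearrangement of 4-alkenyl-4-hydroxy- or 4-silyloxycyclobut-2-enones to hydroquinones. No stereocentre is created, since the racemic carbinol carbon and the CH2 carbon both become aromatic sp2 centres. The step needs the alkenyl group and not the silyloxy group to rotate toward the ketene, which the strong outward preference of an oxygen donor on the ring-opening carbon secures, and the substitution pattern cannot scramble because C19H39, H, OSiEt3 and OMe are already fixed on the six atoms that become the ring. Dilute, strictly aprotic conditions should keep the ketene from intermolecular capture.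

Step 5
Reactants: 15 3-methoxy-5-nonadecyl-4-[(triethylsilyl)oxy]phenol
Product: 16 2-methoxy-6-nonadecylcyclohexa-2,5-diene-1,4-dione
Conditions: (NH4)2Ce(NO3)6 (2.5 equiv), MeCN/THF/H2O, 0 °C, 15 min
Reagents that add atoms: none
Why: Tetravalent cerium removes two electrons from the electron-rich para-silyloxyphenol and water takes the silyl group as silanol (oxidative desilylation of a hydroquinone monoether to the para-quinone), a fast reaction at 0 °C that should leave the 2-methoxy group and the saturated chain untouched.

**Compound list**

1 | diisopropyl squarate, 3,4-di(propan-2-yloxy)cyclobut-3-ene-1,2-dione | CC(C)OC1=C(OC(C)C)C(=O)C1=O | starting material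
2 | 4-hydroxy-2,3-di(propan-2-yloxy)cyclobut-2-en-1-one (racemic) | CC(C)OC1=C(OC(C)C)C(O)C1=O | intermediate
3 | 3-(propan-2-yloxy)cyclobut-3-ene-1,2-dione (isopropyl semisquarate) | CC(C)OC1=CC(=O)C1=O | intermediate
4 | methyl vinyl ether (methoxyethene) | COC=C | starting material
5 | 1-methoxyvinyllithium, (1-methoxyethenyl)lithium | [Li]C(=C)OC | intermediate
6 | lithium 1-(1-methoxyethenyl)-4-oxo-2-(propan-2-yloxy)cyclobut-2-en-1-olate (racemic) | [Li+].[O-]C1(C(=C)OC)C(OC(C)C)=CC1=O | intermediate
7 | 4-(1-methoxyethenyl)-3-(propan-2-yloxy)-4-[(triethylsilyl)oxy]cyclobut-2-en-1-one (racemic) | CC[Si](CC)(CC)OC1(C(=C)OC)C(OC(C)C)=CC1=O | intermediate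
8 | 1-bromononadecane | CCCCCCCCCCCCCCCCCCCBr | starting material
9 | nonadecylmagnesium bromide | CCCCCCCCCCCCCCCCCCC[Mg]Br | intermediate
10 | bromomagnesium 4-(1-methoxyethenyl)-1-nonadecyl-3-(propan-2-yloxy)-4-[(triethylsilyl)oxy]cyclobut-2-en-1-olate (diastereomer mixture) | CCCCCCCCCCCCCCCCCCCC1(O[Mg]Br)C=C(OC(C)C)C1(O[Si](CC)(CC)CC)C(=C)OC | intermediate
11 | 4-(1-methoxyethenyl)-1-nonadecyl-3-(propan-2-yloxy)-4-[(triethylsilyl)oxy]cyclobut-2-en-1-yl trifluoroacetate (diastereomer mixture) | CCCCCCCCCCCCCCCCCCCC1(OC(=O)C(F)(F)F)C=C(OC(C)C)C1(O[Si](CC)(CC)CC)C(=C)OC | intermediate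
12 | 4-(1-methoxyethenyl)-3-nonadecyl-4-[(triethylsilyl)oxy]cyclobut-2-en-1-one (racemic) | CCCCCCCCCCCCCCCCCCCC1=CC(=O)C1(O[Si](CC)(CC)CC)C(=C)OC | intermediate
13 | 5-methoxy-3-nonadecyl-4-[(triethylsilyl)oxy]hexa-1,3,5-trien-1-one, ketenyl CH and methoxyethenyl group cis on the central double bond | CCCCCCCCCCCCCCCCCCC/C(C=C=O)=C(\O[Si](CC)(CC)CC)C(=C)OC | intermediate
14 | 5-methoxy-3-nonadecyl-4-[(triethylsilyl)oxy]cyclohexa-2,4-dien-1-one | CCCCCCCCCCCCCCCCCCCC1=CC(=O)CC(OC)=C1O[Si](CC)(CC)CC | intermediate
15 | 3-methoxy-5-nonadecyl-4-[(triethylsilyl)oxy]phenol | CCCCCCCCCCCCCCCCCCCc1cc(O)cc(OC)c1O[Si](CC)(CC)CC | intermediate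
16 | 2-methoxy-6-nonadecylcyclohexa-2,5-diene-1,4-dione (2-methoxy-6-nonadecyl-1,4-benzoquinone) | CCCCCCCCCCCCCCCCCCCC1=CC(=O)C=C(OC)C1=O | target

**Step count and risks**

Total steps: 5. Longest linear sequence: 5 steps (1 → 3 → 7 → 12 → 15 → 16).

Steps most likely to fail:

1. Step 3. What may go wrong: loss of the 1-methoxyethenyl enol ether (protonolysis or C-trifluoroacetylation) or of the silyl ether while the tertiary carbinol is ionised; silyl migration between the two vicinal oxygens in the alkoxide; reduction instead of addition by the Grignard reagent.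
 Fallback (the transposition is finished before any enol ether is present): the sequence sets out from 1 and comes back at 12. Nonadecylmagnesium bromide 9 would add to one squarate carbonyl to give 4-hydroxy-2,3-di(propan-2-yloxy)-4-nonadecylcyclobut-2-en-1-one F1. Reduction of its remaining carbonyl with i-Bu2AlH would give 2,3-di(propan-2-yloxy)-1-nonadecylcyclobut-2-ene-1,4-diol F2, and 6 M HCl would then effect a double 1,3-transposition to 3-nonadecylcyclobut-3-ene-1,2-dione F3, a robust compound free of sensitive groups. 1-Methoxyvinyllithium 5 at −78 °C would then add to the carbonyl attached to the alkyl-bearing ring carbon (the one not conjugated to a β-alkyl group) to give lithium 1-(1-methoxyethenyl)-2-nonadecyl-4-oxocyclobut-2-en-1-olate F4, and Et3SiCl would convert it into 12. The site preference in this addition is an electronic expectation only, so a regioisomeric adduct might have to be removed by chromatography.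

2. Step 2. What may go wrong: poor site selectivity (attack at the vinylogous ester carbonyl or conjugate addition at the unsubstituted ring carbon), double addition, or fragmentation of the alkoxide before it is silylated.
 Fallback (no carbonyl site selection; the same C4–C3 bond is closed at the phenol oxidation level): the sequence sets out from 8, uses 5 for the tin reagent, and comes back at 16. LiC≡CH·H2NCH2CH2NH2 in DMSO would convert 8 into heneicos-1-yne F5. Dichloroketene F6, made in the flask from Cl3CCOCl and Zn/Cu couple in Et2O/DME, would add in a [2+2] cycloaddition (ketene carbonyl carbon to the terminal alkyne carbon) to give 4,4-dichloro-3-nonadecylcyclobut-2-en-1-one F7. One equivalent of Zn in AcOH/TMEDA/EtOH at 0 °C would remove one chlorine to give 4-chloro-3-nonadecylcyclobut-2-en-1-one F8. Tributyl(1-methoxyethenyl)stannane F9, from 5 and Bu3SnCl, would be joined to F8 by Stille coupling (Pd2(dba)3 as source of zerovalent palladium, tri(2-furyl)phosphine, dioxane, 50 → 100 °C). The coupled 4-(1-methoxyethenyl)-3-nonadecylcyclobut-2-en-1-one F10 would open and close at the reaction temperature to 3-methoxy-5-nonadecylphenol F11. Teuber oxidation with (KSO3)2NO in buffered acetone/water at the free position para to the hydroxyl would then give 16.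

3. Step 4. What may go wrong: diversion of the ketene (dimerisation, capture by traces of water, [2+2] addition to the enol ether) or thermal desilylation with aerial oxidation, giving mixtures.
 Fallback (the ring is taken from an arene instead of being built): the sequence sets out from 8 and comes back at 16. Guaiacol would be protected (NaH, MeOCH2Cl, THF) as 1-methoxy-2-(methoxymethoxy)benzene F12. Directed ortho-lithiation next to the acetal oxygen (n-BuLi, TMEDA, THF, 0 °C) would give [3-methoxy-2-(methoxymethoxy)phenyl]lithium F13, and alkylation with 8 would give 1-methoxy-2-(methoxymethoxy)-3-nonadecylbenzene F14. HCl in MeOH would release 2-methoxy-6-nonadecylphenol F15. Oxidation of its free para position with O2 and Co(salen) (N,N′-bis(salicylidene)ethylenediaminocobalt, divalent cobalt) in DMF, or with (KSO3)2NO, would give 16.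

**Further compounds**

F1 | step 3 | 4-hydroxy-2,3-di(propan-2-yloxy)-4-nonadecylcyclobut-2-en-1-one | CCCCCCCCCCCCCCCCCCCC1(O)C(OC(C)C)=C(OC(C)C)C1=O
F2 | step 3 | 2,3-di(propan-2-yloxy)-1-nonadecylcyclobut-2-ene-1,4-diol | CCCCCCCCCCCCCCCCCCCC1(O)C(OC(C)C)=C(OC(C)C)C1O
F3 | step 3 | 3-nonadecylcyclobut-3-ene-1,2-dione | CCCCCCCCCCCCCCCCCCCC1=CC(=O)C1=O
F4 | step 3 | lithium 1-(1-methoxyethenyl)-2-nonadecyl-4-oxocyclobut-2-en-1-olate | [Li+].[O-]C1(C(=C)OC)C(CCCCCCCCCCCCCCCCCCC)=CC1=O
F5 | step 2 | heneicos-1-yne | CCCCCCCCCCCCCCCCCCCC#C
F6 | step 2 | dichloroketene | ClC(Cl)=C=O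
F7 | step 2 | 4,4-dichloro-3-nonadecylcyclobut-2-en-1-one | CCCCCCCCCCCCCCCCCCCC1=CC(=O)C1(Cl)Cl
F8 | step 2 | 4-chloro-3-nonadecylcyclobut-2-en-1-one | CCCCCCCCCCCCCCCCCCCC1=CC(=O)C1Cl
F9 | step 2 | tributyl(1-methoxyethenyl)stannane | CCCC[Sn](CCCC)(CCCC)C(=C)OC
F10 | step 2 | 4-(1-methoxyethenyl)-3-nonadecylcyclobut-2-en-1-one | CCCCCCCCCCCCCCCCCCCC1=CC(=O)C1C(=C)OC
F11 | step 2 | 3-methoxy-5-nonadecylphenol | CCCCCCCCCCCCCCCCCCCc1cc(O)cc(OC)c1
F12 | step 4 | 1-methoxy-2-(methoxymethoxy)benzene | COCOc1ccccc1OC
F13 | step 4 | [3-methoxy-2-(methoxymethoxy)phenyl]lithium | [Li]c1cccc(OC)c1OCOC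
F14 | step 4 | 1-methoxy-2-(methoxymethoxy)-3-nonadecylbenzene | CCCCCCCCCCCCCCCCCCCc1cccc(OC)c1OCOC
F15 | step 4 | 2-methoxy-6-nonadecylphenol | CCCCCCCCCCCCCCCCCCCc1cccc(OC)c1O
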